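**Assumption:** syringol, 2,3-dimethylmaleic anhydride and [4-(benzyloxy)-3-methoxyphenyl]boronic acid are taken as commercial. The absolute sense of step 4 is fixed by choice of ligand antipode, which I cannot assign from memory and which must be checked on the first run.

## Retrosynthetic overview

- The target is the erythro ("pseudo-meso") dibenzylbutane, (S) at the guaiacyl-side carbon and (R) at the syringyl-side carbon. It is chiral only because the two aryl groups differ by one OMe.
- Both benzylic CH2 groups are traced back to aryl ketones, giving an anti-2,3-dimethyl-1,4-diaryl-1,4-dione; the benzyl ethers come off in the same hydrogenolysis.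
- The guaiacyl ketone comes from a carboxylic acid by Pd-catalysed acylative Suzuki coupling.
- Key step: the syringyl keto acid comes from meso-2,3-dimethylsuccinic anhydride by Rh-catalysed enantioselective arylative ring opening with an arylzinc. This one C–C bond formation breaks the mirror symmetry and fixes both stereocentres.
- No rings are built: both arenes are bought intact (syringol, the boronic acid), and the only ring manipulated is the anhydride, which is opened.

## Route

**Step 1**
Reactants: 1, 2,6-dimethoxyphenol (syringol)
Product: 2, 4-bromo-2,6-dimethoxyphenol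
Conditions: NBS (1.0 equiv), CHCl3, −40 °C → rt
Reagents that add atoms: N-bromosuccinimide, O=C1CCC(=O)N1Br
Why: Electrophilic aromatic bromination; the free OH directs para (both ortho positions carry OMe), and low temperature with one equivalent limits oxidation to the quinone.

**Step 2**
Reactants: 2, 4-bromo-2,6-dimethoxyphenol
Product: 3, 2-(benzyloxy)-5-bromo-1,3-dimethoxybenzene
Conditions: BnBr, K2CO3, DMF, rt
Reagents that add atoms: benzyl bromide, BrCc1ccccc1
Why: Williamson etherification; benzyl survives organolithium/zinc chemistry and is removed for free in the last step.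

**Step 3**
Reactants: 4, 2,3-dimethylmaleic anhydride
Product: 5, cis-(meso)-2,3-dimethylsuccinic anhydride [(3R,4S)-3,4-dimethyloxolane-2,5-dione]
Conditions: H2 (4 atm), 10% Pd/C, dry EtOAc, rt
Reagents that add atoms: none
Why: Heterogeneous catalytic hydrogenation adds both hydrogens to one face of the planar alkene, so only the cis (meso, achiral) anhydride forms; this sets the erythro relationship of the two methyl-bearing carbons.

**Step 4 (key step)**
Reactants: 3, 2-(benzyloxy)-5-bromo-1,3-dimethoxybenzene; 5, cis-2,3-dimethylsuccinic anhydride
Product: 6, (2R,3S)-4-[4-(benzyloxy)-3,5-dimethoxyphenyl]-2,3-dimethyl-4-oxobutanoic acid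
Conditions: 3 (1.4 equiv), n-BuLi, THF, −78 °C; Zn(OTf)2, −78 °C → rt; then 5, [Rh(cod)Cl]2 (4 mol %), TADDOL-derived phosphoramidite (TADDOL–PNMe2, 8 mol %), DMF, 50 °C; 1 M HCl work-up
Reagents that add atoms: none (all heavy atoms come from 3 and 5)
Why: Rh-catalysed enantioselective desymmetrising acyl cross-coupling of a meso anhydride with an arylzinc: the chiral Rh(I) complex inserts into one enantiotopic C(acyl)–O bond (the carbonyl on the (S)-configured carbon), then transmetallation and reductive elimination give the keto acid. The stereocentres are not touched, so the cis relationship becomes anti-(2R,3S) and the ligand antipode sets the absolute configuration.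

Because the target is pseudo-meso, introducing the two aryl groups in the opposite order with the same ligand gives the opposite enantiomer, so either sense of induction can be used. The acid is isolated by base/acid extraction and its ee can be raised by crystallisation (free acid or an amine salt).

**Step 5**
Reactants: 6, the keto acid; 7, [4-(benzyloxy)-3-methoxyphenyl]boronic acid
Product: 8, (2R,3S)-1-[4-(benzyloxy)-3-methoxyphenyl]-4-[4-(benzyloxy)-3,5-dimethoxyphenyl]-2,3-dimethylbutane-1,4-dione
Conditions: 7 (1.2 equiv), Pd(OAc)2 (3 mol %), P(4-MeOC6H4)3 (7 mol %), Piv2O (1.5 equiv), THF, H2O (2.5 equiv), 60 °C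
Reagents that add atoms: none besides reactant 7, COc1cc(B(O)O)ccc1OCc1ccccc1
Why: Pd-catalysed acylative Suzuki–Miyaura coupling (Gooßen ketone synthesis): the acid forms a mixed pivalic anhydride in situ, Pd(0) inserts at the less hindered acyl C–O bond and couples with the boronic acid. The conditions are base-free and tolerate the existing aryl ketone, so neither α-stereocentre is touched.

**Step 6**
Reactants: 8, the 1,4-diketone
Product: 9, 4-[(2R,3S)-4-(4-hydroxy-3-methoxyphenyl)-2,3-dimethylbutyl]-2,6-dimethoxyphenol (target)
Conditions: H2 (4 atm), 20% Pd(OH)2/C, EtOAc–EtOH, rt → 40 °C, until no C=O remains; then add AcOH, cat. HClO4, H2, 40 °C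
Reagents that add atoms: none
Why: Pd-catalysed hydrogenation and benzylic hydrogenolysis: both electron-rich aryl ketones go to benzylic alcohols (or the derived 2,5-diaryl-tetrahydrofuran) and then to CH2, and both ArO–Bn bonds are cleaved. Acid is added only after the carbonyls are gone, which avoids Paal–Knorr furan formation and enolisation, so C2/C3 keep their configuration (the R/S labels swap relative to 8 only because CIP priorities change when C=O becomes CH2).

## Compound list

1 | 2,6-dimethoxyphenol (syringol) | COc1cccc(OC)c1O | starting material
2 | 4-bromo-2,6-dimethoxyphenol | COc1cc(Br)cc(OC)c1O | intermediate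
3 | 2-(benzyloxy)-5-bromo-1,3-dimethoxybenzene | COc1cc(Br)cc(OC)c1OCc1ccccc1 | intermediate
4 | 2,3-dimethylmaleic anhydride | CC1=C(C)C(=O)OC1=O | starting material
5 | cis-(meso)-2,3-dimethylsuccinic anhydride | C[C@H]1C(=O)OC(=O)[C@H]1C | intermediate
6 | (2R,3S)-4-[4-(benzyloxy)-3,5-dimethoxyphenyl]-2,3-dimethyl-4-oxobutanoic acid | OC(=O)[C@H](C)[C@H](C)C(=O)c1cc(OC)c(OCc2ccccc2)c(OC)c1 | intermediate
7 | [4-(benzyloxy)-3-methoxyphenyl]boronic acid | COc1cc(B(O)O)ccc1OCc1ccccc1 | starting material
8 | (2R,3S)-1-[4-(benzyloxy)-3-methoxyphenyl]-4-[4-(benzyloxy)-3,5-dimethoxyphenyl]-2,3-dimethylbutane-1,4-dione | COc1cc(C(=O)[C@H](C)[C@H](C)C(=O)c2cc(OC)c(OCc3ccccc3)c(OC)c2)ccc1OCc1ccccc1 | intermediate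
9 | 4-[(2R,3S)-4-(4-hydroxy-3-methoxyphenyl)-2,3-dimethylbutyl]-2,6-dimethoxyphenol | COc1cc(C[C@H](C)[C@H](C)Cc2cc(OC)c(O)c(OC)c2)ccc1O | target

## Summary

Total steps: 6.
Longest linear sequence: 5 (1 → 2 → 3 → 6 → 8 → 9); the anhydride branch (4 → 5) is one step and joins at step 4.

Steps most likely to fail, each with a fallback that changes the approach:

1. **Step 4 (Rh desymmetrisation).** The hindered 4-benzyloxy-3,5-dimethoxyphenylzinc may give low yield or ee, and the sense of induction is unverified. Fallback: desymmetrise 5 by C–O bond formation instead (cinchona-alkaloid-mediated methanolysis to the enantioenriched hemiester), then build the two aryl ketones one terminus at a time via thioesters and Fukuyama coupling with the arylzincs.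
2. **Step 5 (acylative Suzuki on a hindered γ-keto acid).** Mixed-anhydride formation or coupling may be slow, or enol-lactone formation may intervene. Fallback: never make the 1,4-diketone. Hydrogenolyse the ketone of 6 first to the 4-aryl-2,3-dimethylbutanoic acid, convert it to the Weinreb amide, add the aryllithium from 4-(benzyloxy)-1-bromo-3-methoxybenzene, and hydrogenolyse the second ketone last.
3. **Step 6 (global hydrogenolysis).** If acid meets unreduced ketone, furan or dihydrofuran formation would erode ee or dr without being obvious by NMR; the reaction may also stall at the diol or tetrahydrofuran. Fallback: go stepwise by hydride and ionic reduction. Reduce 8 with NaBH4 to the 1,4-diol, deoxygenate the bis-benzylic diol (or its tetrahydrofuran) with Et3SiH/BF3·OEt2, then debenzylate separately with H2, Pd/C under neutral conditions.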